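**Strategy.** The plan opens the furan (ring A: O, C22, C23, C24, C25) across its C23=C24 bond rather than at a C–O bond. It exploits the fact that ring A is 2-monosubstituted. C23, C24 and C25 carry only hydrogen, so the ring maps onto two plain vinyl groups tied together through an O–C25 acetal. In one flask, ruthenium-catalysed diene metathesis forges C23=C24. Acid then expels ethanol and delivers the aromatic ring with the whole C1–C21 diynyl chain already in place. Precursor 12 is the mixed ethyl acrolein acetal of a silyl-protected C24 enediynol, assembled from two arms by a Cadiot–Chodkiewicz coupling at C15–C16.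

Key step: step 8

Remark: locants are those of the target (C1 = CH2OH carbon, C14–C17 = diyne, C22 = chain-bearing furan carbon). C1–C12 come from 6, C13–C15 from 8, C16–C22 from 1, C23 from the vinyl Grignard reagent, and C24–C25 from 4. The target is achiral, so 3 is carried as the racemate and 5, 12 and 13 as diastereomer mixtures.

Step 1
Reactants: 1 hept-6-yn-1-ol
Product: 2 hept-6-ynal
Conditions: Dess–Martin periodinane (1.2 equiv), CH2Cl2, 0 °C to rt
Reagents that add atoms: none
Why: Dess–Martin oxidation takes a primary alcohol to the aldehyde without over-oxidation under near-neutral, anhydrous conditions that leave the terminal alkyne alone; the volatile aldehyde should be concentrated cold and used at once.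

Step 2
Reactants: 2 hept-6-ynal
Product: 3 non-1-en-8-yn-3-ol (racemic)
Conditions: CH2=CHMgBr (1.2 equiv), THF, −78 to 0 °C; then H2O
Reagents that add atoms: vinylmagnesium bromide, C=C[Mg]Br
Why: Grignard 1,2-addition to the aldehyde is much faster at low temperature than deprotonation of the alkyne C–H, and the new carbinol centre (future C22) is deliberately left racemic because it becomes sp2 in step 8.

Step 3
Reactants: 3 non-1-en-8-yn-3-ol, 4 acrolein diethyl acetal (3,3-diethoxyprop-1-ene)
Product: 5 3-[(1-ethoxyprop-2-en-1-yl)oxy]non-1-en-8-yne (diastereomer mixture)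
Conditions: 4 (5 equiv), PPTS (5 mol%), toluene, 90 °C, EtOH–toluene azeotrope distilled off; Et3N quench; Et3N-deactivated SiO2
Reagents that add atoms: none
Why: In this acid-catalysed transacetalisation PPTS ionises 4 to the 1-ethoxyallyl oxocarbenium ion, 3 captures it, the excess of 4 and removal of ethanol pull the equilibrium towards the mixed acetal, and the new acetal centre (future C25) forms unselectively, which does not matter because step 8 erases it.

Step 4
Reactants: 6 12-bromododecan-1-ol
Product: 7 [(12-bromododecyl)oxy](tert-butyl)diphenylsilane
Conditions: TBDPSCl (1.1 equiv), imidazole (2 equiv), CH2Cl2, 0 °C to rt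
Reagents that add atoms: tert-butyldiphenylsilyl chloride, CC(C)(C)[Si](Cl)(c1ccccc1)c1ccccc1
Why: Imidazole-promoted silylation of a primary alcohol is routine, and TBDPS is chosen because it should withstand the organolithium, the AgNO3/NBS step, the aqueous amine and the PPTS/ethanol of later steps while keeping the C1 hydroxyl out of any acetal exchange.

Step 5
Reactants: 7 [(12-bromododecyl)oxy](tert-butyl)diphenylsilane, 8 1-(trimethylsilyl)propyne
Product: 10 tert-butyldiphenyl{[15-(trimethylsilyl)pentadec-14-yn-1-yl]oxy}silane, via 3-lithio-1-(trimethylsilyl)propyne 9 (not isolated)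
Conditions: 8 (1.5 equiv), n-BuLi (1.4 equiv), THF, −78 to −20 °C; then 7, DMPU, −78 °C to rt
Reagents that add atoms: none
Why: In this SN2 propargylation of a primary bromide the silyl group steers the ambident lithiated propyne to react at its CH2 terminus rather than as an allenyl anion, so C13–C15 are added in one operation, and keeping n-BuLi below the amount of 8 leaves none to attack 7.

Step 6
Reactants: 10 tert-butyldiphenyl{[15-(trimethylsilyl)pentadec-14-yn-1-yl]oxy}silane
Product: 11 [(15-bromopentadec-14-yn-1-yl)oxy](tert-butyl)diphenylsilane
Conditions: NBS (1.2 equiv), AgNO3 (20 mol%), acetone, rt, dark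
Reagents that add atoms: N-bromosuccinimide, O=C1CCC(=O)N1Br
Why: In this silver-catalysed bromodesilylation AgNO3 converts the alkynylsilane into a silver acetylide that NBS brominates, so the 1-bromoalkyne is reached without a separate desilylation and the saturated chain and TBDPS ether offer no competing site.

Step 7
Reactants: 5 3-[(1-ethoxyprop-2-en-1-yl)oxy]non-1-en-8-yne, 11 [(15-bromopentadec-14-yn-1-yl)oxy](tert-butyl)diphenylsilane
Product: 12 tert-butyl({22-[(1-ethoxyprop-2-en-1-yl)oxy]tetracos-23-ene-14,16-diyn-1-yl}oxy)diphenylsilane (diastereomer mixture)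
Conditions: 5 (1.3 equiv), CuCl (10 mol%), NH2OH·HCl (30 mol%), n-BuNH2 (30% aq.), Et2O, 0 °C to rt; work-up at pH 9 (aq. NH3/NH4Cl); Et3N-deactivated SiO2
Reagents that add atoms: none
Why: In this Cadiot–Chodkiewicz coupling the copper acetylide of 5 joins bromoalkyne 11 at C15–C16, hydroxylamine holds the copper in its monovalent state to suppress oxidative dimerisation, and the basic medium is one in which the mixed acetal, the vinyl groups and the silyl ether are inert.

Step 8
Reactants: 12 tert-butyl({22-[(1-ethoxyprop-2-en-1-yl)oxy]tetracos-23-ene-14,16-diyn-1-yl}oxy)diphenylsilane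
Product: 14 tert-butyl{[21-(furan-2-yl)henicosa-14,16-diyn-1-yl]oxy}diphenylsilane (TBDPS ether of the target), via 2-ethoxy-2,5-dihydrofuran acetal 13 (not isolated)
Conditions: RuCl2(H2IMes)(PCy3)(=CHPh) (second-generation Grubbs catalyst, 5 mol%), CH2Cl2 (5 mM, passed through basic Al2O3), 40 °C, argon sparge; then PPTS (20 mol%), rt
Reagents that add atoms: none
Why: After the benzylidene has been exchanged for one of the two vinyl termini, the ruthenium carbene adds across the other vinyl group to a ruthenacyclobutane whose fragmentation leaves C23=C24 inside the new ring and gives off ethene (13); PPTS then ionises the C25–OEt bond to an alkene-conjugated oxocarbenium ion, and loss of H-22 makes ring A aromatic. The closest known reaction type is this very one, ring-closing metathesis of allyl acrolein mixed acetals to 2-alkoxy-2,5-dihydrofurans followed by acid-promoted loss of the alcohol, here applied to a substrate that carries a remote diyne. Ring A closes as a five-membered ring from a 4-oxa-1,6-diene with the new double bond endocyclic, the most favourable ring size for diene metathesis. No lasting stereocentre is formed: C22 and C25 both end up sp2, so every stereoisomer of 12 funnels into one achiral product and no controlling element is called for. The selectivity required is alkene over alkyne, and the substrate secures it because two unhindered monosubstituted alkenes sit in a 1,6-relationship, whereas the internal, dialkyl-flanked diyne can be reached from the C23 carbene only through a seven-membered enyne closure or bimolecularly, pathways further disfavoured by high dilution and by sweeping out ethene. The acid is withheld until the diene is consumed so that the acetal tether is not cleaved prematurely, and the TBDPS ether should tolerate PPTS and the liberated ethanol.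

Step 9
Reactants: 14 tert-butyl{[21-(furan-2-yl)henicosa-14,16-diyn-1-yl]oxy}diphenylsilane
Product: 15 21-(furan-2-yl)henicosa-14,16-diyn-1-ol (target, CNP0078078.0)
Conditions: TBAF (1.2 equiv), THF, 0 °C to rt; then H2O
Reagents that add atoms: none
Why: Fluoride-mediated desilylation is driven by the strong Si–F bond and proceeds under mild conditions to which the furan and the dialkyl diyne are indifferent.

**Compound list**

1 | hept-6-yn-1-ol | C#CCCCCCO | starting material
2 | hept-6-ynal | C#CCCCCC=O | intermediate
3 | non-1-en-8-yn-3-ol (racemic) | C=CC(O)CCCCC#C | intermediate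
4 | acrolein diethyl acetal (3,3-diethoxyprop-1-ene) | C=CC(OCC)OCC | starting material
5 | 3-[(1-ethoxyprop-2-en-1-yl)oxy]non-1-en-8-yne (diastereomer mixture) | C=CC(OCC)OC(C=C)CCCCC#C | intermediate
6 | 12-bromododecan-1-ol | OCCCCCCCCCCCCBr | starting material
7 | [(12-bromododecyl)oxy](tert-butyl)diphenylsilane | CC(C)(C)[Si](c1ccccc1)(c1ccccc1)OCCCCCCCCCCCCBr | intermediate
8 | 1-(trimethylsilyl)propyne | CC#C[Si](C)(C)C | starting material
9 | 3-lithio-1-(trimethylsilyl)propyne, [3-(trimethylsilyl)prop-2-yn-1-yl]lithium (not isolated) | [Li]CC#C[Si](C)(C)C | intermediate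
10 | tert-butyldiphenyl{[15-(trimethylsilyl)pentadec-14-yn-1-yl]oxy}silane | CC(C)(C)[Si](c1ccccc1)(c1ccccc1)OCCCCCCCCCCCCCC#C[Si](C)(C)C | intermediate
11 | [(15-bromopentadec-14-yn-1-yl)oxy](tert-butyl)diphenylsilane | CC(C)(C)[Si](c1ccccc1)(c1ccccc1)OCCCCCCCCCCCCCC#CBr | intermediate
12 | 22-(1-ethoxyprop-2-en-1-yloxy)tetracos-23-ene-14,16-diyn-1-ol TBDPS ether (diastereomer mixture) | C=CC(OCC)OC(C=C)CCCCC#CC#CCCCCCCCCCCCCCO[Si](c1ccccc1)(c1ccccc1)C(C)(C)C | intermediate
13 | 21-(5-ethoxy-2,5-dihydrofuran-2-yl)henicosa-14,16-diyn-1-ol TBDPS ether (diastereomer mixture, not isolated) | CCOC1C=CC(CCCCC#CC#CCCCCCCCCCCCCCO[Si](c2ccccc2)(c2ccccc2)C(C)(C)C)O1 | intermediate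
14 | 21-(furan-2-yl)henicosa-14,16-diyn-1-ol TBDPS ether | CC(C)(C)[Si](c1ccccc1)(c1ccccc1)OCCCCCCCCCCCCCC#CC#CCCCCc1ccco1 | intermediate
15 | 21-(furan-2-yl)henicosa-14,16-diyn-1-ol | OCCCCCCCCCCCCCC#CC#CCCCCc1ccco1 | target

**Total step count:** 9.
**Longest linear sequence:** 6 steps (4, 5, 6, 7, 8, 9). The arm 1, 2, 3, 7, 8, 9 is equally long.

**Steps most likely to fail**

1. **Step 8.**
   - The ruthenium carbene may be diverted into enyne metathesis with the conjugated diyne, held back by coordination to it, or consumed in cross-enyne reaction with liberated ethene. Ring closure would then stall or oligomers would build up.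
   - The fallback closes the ring before any diyne exists and sets out from 5. Deprotonation with n-BuLi (THF, −78 °C) gives the lithium acetylide of 5 F1.
   - Me3SiCl caps F1 to {7-[(1-ethoxyprop-2-en-1-yl)oxy]non-8-en-1-yn-1-yl}trimethylsilane F2.
   - The same metathesis on this diyne-free diene, whose silyl-capped alkyne is a very poor enyne partner, should give [6-(5-ethoxy-2,5-dihydrofuran-2-yl)hex-1-yn-1-yl]trimethylsilane F3.
   - PPTS aromatises F3 in the same flask to [6-(furan-2-yl)hex-1-yn-1-yl]trimethylsilane F4.
   - K2CO3 in MeOH frees 2-(hex-5-yn-1-yl)furan F5. Cadiot–Chodkiewicz coupling of F5 with 11 under the conditions of step 7 comes back to the route at 14.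

2. **Step 3.**
   - The exchange is an equilibrium. It may stop short, run on to the symmetrical bis(allylic) acetal, or revert during isolation through acid-induced loss of the acetal.
   - The fallback sets out from 3 and replaces exchange by an irreversible addition.
   - 1-Ethoxypropa-1,2-diene (ethoxyallene) F6 is obtained from commercial ethyl propargyl ether by KOtBu-catalysed isomerisation.
   - Catalytic PPTS (CH2Cl2, 0 °C) protonates F6 at its central carbon to the same 1-ethoxyallyl cation, which 3 captures. This is the classical Brønsted-acid-catalysed addition of alcohols to allenyl ethers.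
   - No ethanol is released, so there is nothing to remove and no back-reaction to fight. The fallback comes back to the route at 5.

3. **Step 7.**
   - Reductive dimerisation of the bromoalkyne and oxidative dimerisation of the terminal alkyne may consume both partners and give three diynes of similar polarity.
   - The acetal may also be lost during aqueous work-up and chromatography.
   - The fallback changes the order of events and sets out from 3 and 11.
   - The free allylic alcohol 3 is coupled with 11 to give 24-[(tert-butyldiphenylsilyl)oxy]tetracos-1-ene-8,10-diyn-3-ol F7.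
   - The hydroxyl group spreads the polarity of cross- and homo-coupled products, and no acid-labile group meets the copper–amine medium.
   - Transacetalisation of F7 with 4 as in step 3 is possible because the C1 hydroxyl is silylated. It comes back to the route at 12, at the price of one more step in the longest linear sequence.

**Further compounds**

F1 | step 8 | lithium acetylide of 5, {7-[(1-ethoxyprop-2-en-1-yl)oxy]non-8-en-1-yn-1-yl}lithium | [Li]C#CCCCCC(C=C)OC(OCC)C=C
F2 | step 8 | {7-[(1-ethoxyprop-2-en-1-yl)oxy]non-8-en-1-yn-1-yl}trimethylsilane | C=CC(OCC)OC(C=C)CCCCC#C[Si](C)(C)C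
F3 | step 8 | [6-(5-ethoxy-2,5-dihydrofuran-2-yl)hex-1-yn-1-yl]trimethylsilane | CCOC1C=CC(CCCCC#C[Si](C)(C)C)O1
F4 | step 8 | [6-(furan-2-yl)hex-1-yn-1-yl]trimethylsilane | C[Si](C)(C)C#CCCCCc1ccco1
F5 | step 8 | 2-(hex-5-yn-1-yl)furan | C#CCCCCc1ccco1
F6 | step 3 | 1-ethoxypropa-1,2-diene (ethoxyallene) | C=C=COCC
F7 | step 7 | 24-[(tert-butyldiphenylsilyl)oxy]tetracos-1-ene-8,10-diyn-3-ol | C=CC(O)CCCCC#CC#CCCCCCCCCCCCCCO[Si](c1ccccc1)(c1ccccc1)C(C)(C)C
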